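**Retrosynthetic overview**

- The quinone comes from oxidative demethylation of its hydroquinone dimethyl ether. No ring is formed in the route; the six-membered ring is bought as an arene and oxidised last.
- The aryl–C1' bond and the 2'E olefin come from carboalumination of a terminal alkyne followed by Pd-catalysed coupling with a benzylic bromide made from 2,6-dimethylhydroquinone.
- The C8'–C9' bond, the C9' carbinol and the 6'E olefin come from one [2,3]-Wittig rearrangement of a geranyl ether of an (S)-isopropenyl carbinol; chirality moves from the C6'–O centre to C9'.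
- That ether comes from (S)-α-hydroxy-γ-butyrolactone (made from L-malic acid) and geranyl bromide: lactone C=O becomes the isopropenyl group, ring CH2O becomes CH2–C≡CH.

Assumption: side-chain carbons are numbered C1'–C16' outward from the ring, and the target is the (9'R) enantiomer encoded by the SMILES.

**Step 1**
Reactants: 1 (3S)-3-hydroxyoxolan-2-one [(S)-α-hydroxy-γ-butyrolactone]; 2 geranyl bromide [(2E)-1-bromo-3,7-dimethylocta-2,6-diene]
Product: 3 (3S)-3-{[(2E)-3,7-dimethylocta-2,6-dien-1-yl]oxy}oxolan-2-one
Conditions: Ag2O (1.5 equiv), 4 Å MS, Et2O, rt, dark, 24–48 h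
Reagents that add atoms: none
Why: Ag2O-promoted Williamson etherification: the hydroxyl attacks the primary allylic bromide in an SN2 sense under non-basic conditions, so the geranyl E-olefin is kept and the enolisable α-stereocentre of the lactone (bought as S) is not epimerised.

**Step 2**
Reactants: 3 (3S)-3-{[(2E)-3,7-dimethylocta-2,6-dien-1-yl]oxy}oxolan-2-one
Product: 4 (3S)-3-{[(2E)-3,7-dimethylocta-2,6-dien-1-yl]oxy}-5-hydroxypentan-2-one (equilibrates with its cyclic hemiketal; used crude)
Conditions: MeLi (1.05 equiv), THF, −78 °C, 30 min; then AcOH (1.1 equiv), −78 °C → rt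
Reagents that add atoms: methyllithium, [Li]C
Why: Mono-addition of an organolithium to a lactone: at −78 °C the tetrahedral lithium hemiketal alkoxide does not collapse, so only one methyl is delivered and cold protonation releases the γ-hydroxy methyl ketone with the adjacent C–O stereocentre intact.

**Step 3**
Reactants: 4 (3S)-3-{[(2E)-3,7-dimethylocta-2,6-dien-1-yl]oxy}-5-hydroxypentan-2-one
Product: 5 (3S)-3-{[(2E)-3,7-dimethylocta-2,6-dien-1-yl]oxy}-4-methylpent-4-en-1-ol
Conditions: Ph3PCH3Br (3 equiv), KOtBu (2.9 equiv), THF, 0 °C; then 4, 0 °C → rt, 2 h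
Reagents that add atoms: methyltriphenylphosphonium bromide, C[P+](c1ccccc1)(c1ccccc1)c1ccccc1.[Br-]
Why: Wittig methylenation: the excess ylide first converts the hydroxyl into its alkoxide and then methylenates the open keto form faster than the ketone enolises toward the alkoxy-bearing carbon, giving the isopropenyl carbinol ether without loss of configuration.

**Step 4**
Reactants: 5 (3S)-3-{[(2E)-3,7-dimethylocta-2,6-dien-1-yl]oxy}-4-methylpent-4-en-1-ol
Product: 6 (3S)-3-{[(2E)-3,7-dimethylocta-2,6-dien-1-yl]oxy}-4-methylpent-4-en-1-yl 4-methylbenzenesulfonate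
Conditions: TsCl (1.2 equiv), Et3N (2 equiv), DMAP (5 mol %), CH2Cl2, 0 °C → rt
Reagents that add atoms: 4-methylbenzenesulfonyl chloride, Cc1ccc(cc1)S(Cl)(=O)=O
Why: Sulfonylation of the only free (primary) hydroxyl turns it into a good leaving group under mild amine-base conditions that leave the allylic ether, the olefins and the stereocentre untouched.

**Step 5**
Reactants: 6 (3S)-3-{[(2E)-3,7-dimethylocta-2,6-dien-1-yl]oxy}-4-methylpent-4-en-1-yl 4-methylbenzenesulfonate
Product: 7 (3S)-3-{[(2E)-3,7-dimethylocta-2,6-dien-1-yl]oxy}-2-methylhept-1-en-6-yne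
Conditions: LiC≡CH·H2NCH2CH2NH2 (2 equiv), DMSO, 15 °C → rt, 3 h
Reagents that add atoms: lithium acetylide (as its ethylenediamine complex), [Li]C#C
Why: SN2 alkylation of acetylide by an unhindered primary tosylate in DMSO gives the terminal alkyne; the stereocentre is two carbons away from the reacting centre and is not involved.

**Step 6** (key step)
Reactants: 7 (3S)-3-{[(2E)-3,7-dimethylocta-2,6-dien-1-yl]oxy}-2-methylhept-1-en-6-yne
Product: 9 (5E,8R,9E)-6,10,14-trimethylpentadeca-5,9,13-trien-1-yn-8-ol, via dilithio ether 8 (not isolated)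
Conditions: n-BuLi (2.4 equiv), THF, −78 → −30 °C, 4 h; then H2O
Reagents that add atoms: none
Why: [2,3]-Wittig rearrangement: after the acetylide forms, the second equivalent of base lithiates the less substituted, doubly activated OCH2 of the geranyl group, and this α-oxy allyllithium bonds to C8' through a five-membered envelope in which the chain on C6' is pseudo-equatorial (giving the 6'E olefin) and the dienyl group is exo, away from the C7' methyl, so the bought S centre at C6' is converted into the R carbinol at C9' as the C8'–C9' bond forms.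

**Step 7**
Reactants: 10 2,6-dimethylbenzene-1,4-diol (2,6-dimethylhydroquinone)
Product: 11 2,5-dimethoxy-1,3-dimethylbenzene
Conditions: MeI (3 equiv), K2CO3 (3 equiv), DMF, rt → 50 °C, N2
Reagents that add atoms: iodomethane, CI
Why: Williamson O-methylation of both phenolic hydroxyls (the hindered one included) with a small, reactive electrophile in a dipolar solvent, run under nitrogen because the hydroquinone anion is air-sensitive.

**Step 8**
Reactants: 11 2,5-dimethoxy-1,3-dimethylbenzene
Product: 12 1-(bromomethyl)-2,5-dimethoxy-3-methylbenzene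
Conditions: NBS (1.0 equiv), AIBN (5 mol %), PhCF3, reflux, hν
Reagents that add atoms: N-bromosuccinimide, BrN1C(=O)CCC1=O
Why: Wohl–Ziegler radical bromination: the two methyl groups are equivalent, so a single monobromide results, and a radical chain in a non-polar solvent favours benzylic hydrogen abstraction over electrophilic ring bromination.

**Step 9**
Reactants: 9 (5E,8R,9E)-6,10,14-trimethylpentadeca-5,9,13-trien-1-yn-8-ol; 12 1-(bromomethyl)-2,5-dimethoxy-3-methylbenzene
Product: 14 (6E,8R,10E,14E)-16-(2,5-dimethoxy-3-methylphenyl)-2,6,10,14-tetramethylhexadeca-2,6,10,14-tetraen-8-ol, via alkenylalane 13 (not isolated)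
Conditions: Me3Al (3.5 equiv), Cp2ZrCl2 (20 mol %), H2O (1 equiv), CH2Cl2, −20 → 0 °C; volatiles removed; then 12 (1.1 equiv), Pd(PPh3)4 (5 mol %), THF, rt; aq. KNaC4H4O6 work-up
Reagents that add atoms: trimethylaluminium, C[Al](C)C
Why: Negishi zirconium-catalysed carboalumination adds Me–Al syn across the terminal alkyne with methyl on the internal carbon (the hydroxyl is masked in situ as its aluminium alkoxide and the trisubstituted olefins are inert), and the (E)-alkenylalane then cross-couples with the benzylic bromide under zerovalent palladium catalysis with retention, giving the 2'E olefin and the aryl–C1' link without touching C9'.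

**Step 10**
Reactants: 14 (6E,8R,10E,14E)-16-(2,5-dimethoxy-3-methylphenyl)-2,6,10,14-tetramethylhexadeca-2,6,10,14-tetraen-8-ol
Product: 15 2-[(2E,6E,9R,10E)-9-hydroxy-3,7,11,15-tetramethylhexadeca-2,6,10,14-tetraen-1-yl]-6-methylcyclohexa-2,5-diene-1,4-dione (target)
Conditions: (NH4)2Ce(NO3)6 (2.5 equiv), MeCN/H2O 2:1, 0 °C, 20 min
Reagents that add atoms: water, O
Why: Oxidative demethylation of the 1,4-dimethoxyarene by tetravalent cerium (two one-electron oxidations, water attacking the ring carbons and methanol leaving) gives the para-quinone within minutes at 0 °C, conditions under which the trisubstituted olefins and the secondary allylic alcohol, and hence the C9' stereocentre, are left alone.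

**Compound list**

1 | (3S)-3-hydroxyoxolan-2-one [(S)-α-hydroxy-γ-butyrolactone] | O[C@H]1CCOC1=O | starting material
2 | geranyl bromide, (2E)-1-bromo-3,7-dimethylocta-2,6-diene | CC(C)=CCC/C(C)=C/CBr | starting material
3 | (3S)-3-{[(2E)-3,7-dimethylocta-2,6-dien-1-yl]oxy}oxolan-2-one | CC(C)=CCC/C(C)=C/CO[C@H]1CCOC1=O | intermediate
4 | (3S)-3-{[(2E)-3,7-dimethylocta-2,6-dien-1-yl]oxy}-5-hydroxypentan-2-one | CC(C)=CCC/C(C)=C/CO[C@@H](CCO)C(C)=O | intermediate
5 | (3S)-3-{[(2E)-3,7-dimethylocta-2,6-dien-1-yl]oxy}-4-methylpent-4-en-1-ol | CC(C)=CCC/C(C)=C/CO[C@@H](CCO)C(C)=C | intermediate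
6 | (3S)-3-{[(2E)-3,7-dimethylocta-2,6-dien-1-yl]oxy}-4-methylpent-4-en-1-yl 4-methylbenzenesulfonate | CC(C)=CCC/C(C)=C/CO[C@@H](CCOS(=O)(=O)c1ccc(C)cc1)C(C)=C | intermediate
7 | (3S)-3-{[(2E)-3,7-dimethylocta-2,6-dien-1-yl]oxy}-2-methylhept-1-en-6-yne | CC(C)=CCC/C(C)=C/CO[C@@H](CCC#C)C(C)=C | intermediate
8 | dilithio ether: 7 lithiated at the alkyne terminus and at the geranyl OCH carbon (not isolated) | CC(C)=CCC/C(C)=C/C([Li])O[C@@H](CCC#C[Li])C(C)=C | intermediate
9 | (5E,8R,9E)-6,10,14-trimethylpentadeca-5,9,13-trien-1-yn-8-ol | CC(C)=CCC/C(C)=C/[C@H](O)C/C(C)=C/CCC#C | intermediate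
10 | 2,6-dimethylbenzene-1,4-diol | Cc1cc(O)cc(C)c1O | starting material
11 | 2,5-dimethoxy-1,3-dimethylbenzene | COc1cc(C)c(OC)c(C)c1 | intermediate
12 | 1-(bromomethyl)-2,5-dimethoxy-3-methylbenzene | COc1cc(C)c(OC)c(CBr)c1 | intermediate
13 | alkenylalane: (1E)-alkenyl(dimethyl)alane from 9 with Me on C2 and the hydroxyl as its dimethylaluminium alkoxide (not isolated) | CC(C)=CCC/C(C)=C/[C@H](O[Al](C)C)C/C(C)=C/CC/C(C)=C/[Al](C)C | intermediate
14 | (6E,8R,10E,14E)-16-(2,5-dimethoxy-3-methylphenyl)-2,6,10,14-tetramethylhexadeca-2,6,10,14-tetraen-8-ol | CC(C)=CCC/C(C)=C/[C@H](O)C/C(C)=C/CC/C(C)=C/Cc1cc(OC)cc(C)c1OC | intermediate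
15 | 2-[(2E,6E,9R,10E)-9-hydroxy-3,7,11,15-tetramethylhexadeca-2,6,10,14-tetraen-1-yl]-6-methylcyclohexa-2,5-diene-1,4-dione | CC(C)=CCC/C(C)=C/[C@H](O)C/C(C)=C/CC/C(C)=C/CC1=CC(=O)C=C(C)C1=O | target

**Step count**

Total: 10 steps. Longest linear sequence: 8 steps (1 → 3 → 4 → 5 → 6 → 7 → 9 → 14 → 15); the arene branch (10 → 11 → 12) is 2 steps.

**Three steps most likely to fail**

Step 6 carries the most risk. The lithiation must occur at the geranyl OCH2 and not at the allylic methine. The E/Z ratio of the new trisubstituted olefin and the fidelity of the chirality transfer both depend on one transition-state preference. The substrate also has to be handled as a dianion because of the alkyne C–H. The fallback sets out from 5 and returns at 9. It moves the rearrangement ahead of the alkyne, so the carbanion chemistry runs on a substrate with no second acidic C–H and the olefin isomers can be separated at a polar diol stage. Alcohol 5 is treated with n-BuLi (2.4 equiv, THF, −78 → −30 °C) and rearranges as its alkoxide to (3E,6R,7E)-4,8,12-trimethyltrideca-3,7,11-triene-1,6-diol F1. Only the primary hydroxyl is tosylated (TsCl, Et3N, CH2Cl2, −10 °C) to give (3E,6R,7E)-6-hydroxy-4,8,12-trimethyltrideca-3,7,11-trien-1-yl 4-methylbenzenesulfonate F2. LiC≡CH·H2NCH2CH2NH2 (3 equiv, DMSO) then displaces the tosylate to give 9.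

Step 9 is the second risk. The free allylic alkoxide sits in a Lewis-acidic aluminium medium, residual Me3Al can methylate the benzylic bromide, and the electron-rich bromide can self-alkylate. The fallback sets out from 9 (with 12) and returns at 14. It reverses the polarity of the coupling. Alkenylalane 13 is quenched with I2 (THF, −30 °C) to (1E,5E,8R,9E)-1-iodo-2,6,10,14-tetramethylpentadeca-1,5,9,13-tetraen-8-ol F3, which is purified free of aluminium. Bromide 12 is inserted with Zn dust and LiCl (THF, rt) to (2,5-dimethoxy-3-methylbenzyl)zinc bromide F4. Negishi coupling of F3 with F4 (2.5 equiv, Pd(PPh3)4, THF, rt) gives 14.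

Step 3 is the third risk. The α-alkoxy ketone can enolise toward the stereocentre under the basic ylide, which would erode the enantiomeric purity that the whole route depends on, and the hemiketal form can react sluggishly. The fallback sets out from 4 and returns at 5. It is a Peterson olefination through a non-basic organocerium addition. Me3SiCH2MgCl with CeCl3 (3 equiv, THF, −78 → 0 °C) adds to the ketone without enolisation to give (3S)-3-{[(2E)-3,7-dimethylocta-2,6-dien-1-yl]oxy}-4-methyl-5-(trimethylsilyl)pentane-1,4-diol F5 as both C4 epimers. KH (THF, 0 °C → rt) then eliminates the silanolate from either epimer to give 5.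

**Further compounds**

F1 | step 6 | (3E,6R,7E)-4,8,12-trimethyltrideca-3,7,11-triene-1,6-diol | CC(C)=CCC/C(C)=C/[C@H](O)C/C(C)=C/CCO
F2 | step 6 | (3E,6R,7E)-6-hydroxy-4,8,12-trimethyltrideca-3,7,11-trien-1-yl 4-methylbenzenesulfonate | CC(C)=CCC/C(C)=C/[C@H](O)C/C(C)=C/CCOS(=O)(=O)c1ccc(C)cc1
F3 | step 9 | (1E,5E,8R,9E)-1-iodo-2,6,10,14-tetramethylpentadeca-1,5,9,13-tetraen-8-ol | CC(C)=CCC/C(C)=C/[C@H](O)C/C(C)=C/CC/C(C)=C/I
F4 | step 9 | (2,5-dimethoxy-3-methylbenzyl)zinc bromide | COc1cc(C)c(OC)c(C[Zn]Br)c1
F5 | step 3 | (3S)-3-{[(2E)-3,7-dimethylocta-2,6-dien-1-yl]oxy}-4-methyl-5-(trimethylsilyl)pentane-1,4-diol (C4 epimers) | CC(C)=CCC/C(C)=C/CO[C@@H](CCO)C(C)(O)C[Si](C)(C)C
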